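The quinone ring is traced back to a resorcylate arene, and this to an open C24 chain. On the ring, C6 (heptadecyl), C2 (OMe) and C4 (C=O) occupy alternate positions, the acetate-derived 1,3,5 pattern. Only the oxygen at C1 is foreign; it sits para to O4, where phenol oxidation delivers it. The key step exploits this pattern. Methyl 3,5,7-trioxotetracosanoate, made from a triacetate ester trianion and methyl stearate, closes its chain C2–C7 bond by intramolecular aldol condensation and aromatises. The only carbocycle, the chain position and both ring oxygens are thus set at once. The surviving ester then directs mono-O-methylation and leaves as CO2, and para-oxidation gives the quinone.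

Key step: step 3

Remark: 2, 5 and 6 are drawn as all-keto tautomers although they are largely enolised; open-chain locants count from the ester carbonyl (C1) of 5 and ring locants are those of the quinone 12; the target has no stereogenic element.

Step 1
Reactants: 1 4-hydroxy-6-methyl-2H-pyran-2-one (triacetic acid lactone)
Product: 2 methyl 3,5-dioxohexanoate
Conditions: Mg(OMe)2 (commercial solution, 2 equiv), MeOH, reflux; then ice-cold 1 M HCl to pH 3–4, CH2Cl2 extraction, no heating of the crude
Reagents that add atoms: magnesium dimethoxide, [Mg+2].C[O-].C[O-]; methanol, CO
Why: Alcoholysis of an enol lactone: magnesium binds the pyranone oxygens, methoxide adds to the lactone carbonyl, and the opened β,δ-diketo ester is held as a magnesium chelate that should keep it from closing back until the cold quench.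

Step 2
Reactants: 2 methyl 3,5-dioxohexanoate; 3 methyl octadecanoate (methyl stearate)
Product: 5 methyl 3,5,7-trioxotetracosanoate, via trilithium trianion 4 (not isolated)
Conditions: 2 (2.2 equiv), LiN(iPr)2 (commercial, 6.8 equiv), THF, −78 → 0 °C; 3 (1 equiv) in THF, 0 °C; poured into ice-cold 1 M HCl–Et2O; recovered 2 removed by water washes and high vacuum; no silica, used crude
Reagents that add atoms: none
Why: Claisen-type C-acylation of a polyanion: the terminal CH2 of 4, the last site deprotonated, is by far the most nucleophilic and should alone attack the ester carbonyl of 3, while the twofold amount of cheap 4 supplies the base that the more acidic product consumes.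

Step 3
Reactants: 5 methyl 3,5,7-trioxotetracosanoate
Product: 7 methyl 2,4-dihydroxy-6-heptadecylbenzoate, via cyclic aldol adduct 6 (not isolated)
Conditions: K2CO3 (2.5 equiv), MeOH–CH2Cl2 (1:1), 0 °C → rt until 5 is consumed; then HCl in MeOH to pH 1–2, rt
Reagents that add atoms: none
Why: Carbonate in methanol interconverts all enolates of 5; the C4 and C6 methylenes, each between two ketones, are the more acidic, but the productive nucleophile is the less stabilised and more reactive β-keto ester enolate at C2, which adds to the C7 ketone to give 6, after which methanolic HCl removes water and the C3 and C5 carbonyls enolise to the phenols of 7. This is the intramolecular aldol condensation and aromatisation by which 3,5,7-triketo esters are known to give orsellinate-type 6-alkyl-2,4-dihydroxybenzoates, here only with a longer alkyl group. The single ring closed is the six-membered carbocycle C2–C3–C4–C5–C6–C7, formed by 6-exo-trig attack on the C7 carbonyl, counted as 6-(enolendo) for the C2=C3 enolate form and 6-(enolexo) for the ester enolate form, both allowed. The two stereocentres of 6 need no control because both become sp2 carbons of the arene. The step needs the C2-to-C7 aldol fold to win over the C6-to-C1 Claisen fold, over acylation of the C5 enol oxygen by the ester and over the reverse aldol fold C8-to-C3; the substrate secures this because a ketone is a much better acceptor than an ester that must expel methoxide, because C8 is only singly activated and is not deprotonated by carbonate, and because the fast reversible aldol addition is pulled forward by irreversible loss of water. A weak base with a non-chelating potassium counter-ion, exclusion of magnesium salts and of strong hydroxide, acid only after ring closure, and methanol as the alcohol (degenerate transesterification) should keep the other branches closed.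

Step 4
Reactants: 7 methyl 2,4-dihydroxy-6-heptadecylbenzoate; 8 iodomethane
Product: 9 methyl 2-hydroxy-4-methoxy-6-heptadecylbenzoate
Conditions: 8 (1.05 equiv), K2CO3 (1.2 equiv), acetone, rt → 40 °C
Reagents that add atoms: iodomethane 8, CI
Why: Williamson-type O-alkylation under weak base: the 2-OH is tied into a six-membered hydrogen bond with the ester carbonyl, so carbonate should ionise, and the limited iodomethane alkylate, only the free and more acidic 4-OH.

Step 5
Reactants: 9 methyl 2-hydroxy-4-methoxy-6-heptadecylbenzoate
Product: 11 3-methoxy-5-heptadecylphenol, via carboxylic acid 10 (not isolated)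
Conditions: KOH (10 equiv), HOCH2CH2OH–H2O (10:1), Ar, 130 → 160 °C; cool, 2 M HCl, extraction
Reagents that add atoms: none
Why: Saponification followed by protodecarboxylation: hot concentrated hydroxide overcomes the shielding of the di-ortho-substituted ester, and salicylate 10, whose carboxyl-bearing carbon is ortho to O− and para to OMe, is protonated at that ipso carbon and expels CO2 (the hydroxide oxygen taken up in 10 leaves with it), so running both events in one pot avoids isolating an acid that would partly decarboxylate anyway.

Step 6
Reactants: 11 3-methoxy-5-heptadecylphenol
Product: 12 2-methoxy-6-heptadecyl-1,4-benzoquinone (target)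
Conditions: ON(SO3K)2 (2.5 equiv), KH2PO4 buffer (pH 6–7), acetone–THF–H2O, vigorous stirring, rt
Reagents that add atoms: dipotassium nitrosodisulfonate ON(SO3K)2, [K+].[K+].[O]N(S(=O)(=O)[O-])S(=O)(=O)[O-]
Why: Teuber oxidation: one nitroxyl radical abstracts the phenolic hydrogen, a second couples through its oxygen at the open para carbon between OMe and the chain, and loss of imidodisulfonate from the dienone leaves the second carbonyl, so the p-quinone should form, with the near-neutral buffer protecting the methoxyquinone from hydrolysis.

Compound list
1 | 4-hydroxy-6-methyl-2H-pyran-2-one (triacetic acid lactone) | CC1=CC(O)=CC(=O)O1 | starting material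
2 | methyl 3,5-dioxohexanoate | CC(=O)CC(=O)CC(=O)OC | intermediate
3 | methyl octadecanoate (methyl stearate) | CCCCCCCCCCCCCCCCCC(=O)OC | starting material
4 | trilithium 2,4,6-trianion of methyl 3,5-dioxohexanoate (formed in the flask, not isolated) | [Li+].[Li+].[Li+].[CH2-]C(=O)[CH-]C(=O)[CH-]C(=O)OC | intermediate
5 | methyl 3,5,7-trioxotetracosanoate | CCCCCCCCCCCCCCCCCC(=O)CC(=O)CC(=O)CC(=O)OC | intermediate
6 | methyl 2-heptadecyl-2-hydroxy-4,6-dioxocyclohexane-1-carboxylate (racemic diastereomer mixture, both centres vanish in 7; not isolated) | CCCCCCCCCCCCCCCCCC1(O)CC(=O)CC(=O)C1C(=O)OC | intermediate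
7 | methyl 2,4-dihydroxy-6-heptadecylbenzoate | CCCCCCCCCCCCCCCCCC1=CC(O)=CC(O)=C1C(=O)OC | intermediate
8 | iodomethane | CI | starting material
9 | methyl 2-hydroxy-4-methoxy-6-heptadecylbenzoate | CCCCCCCCCCCCCCCCCC1=CC(OC)=CC(O)=C1C(=O)OC | intermediate
10 | 2-hydroxy-4-methoxy-6-heptadecylbenzoic acid (present as its potassium salt, not isolated) | CCCCCCCCCCCCCCCCCC1=CC(OC)=CC(O)=C1C(=O)O | intermediate
11 | 3-methoxy-5-heptadecylphenol | CCCCCCCCCCCCCCCCCC1=CC(OC)=CC(O)=C1 | intermediate
12 | 2-methoxy-6-heptadecyl-1,4-benzoquinone | CCCCCCCCCCCCCCCCCC1=CC(=O)C=C(OC)C1=O | target

Total step count: 6. Longest linear sequence: 6 steps (1 → 2 → 5 → 7 → 9 → 11 → 12).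

Steps most likely to fail

**Risk 1, step 2.**
- The α-methylene of 3 may transfer a proton to the terminal carbanion instead of being acylated.
- Conversion may stall as the product drains base.
- The chain may cyclise prematurely during the quench.

The fallback carries the carboxyl end as a masked acylketene instead of an ester enolate. It sets out from 3, which MeNH(OMe)·HCl and iPrMgCl in THF should convert into N-methoxy-N-methyloctadecanamide F1. Commercial 2,2,6-trimethyl-4H-1,3-dioxin-4-one is C-acetylated at its methyl group (LiN(SiMe3)2, then acetyl chloride, THF, −78 °C) to 2,2-dimethyl-6-(2-oxopropyl)-4H-1,3-dioxin-4-one F2. F2 is doubly deprotonated with LiN(iPr)2 and acylated by F1, whose chelated tetrahedral adduct neither collapses nor consumes base before the quench. This gives 6-(2,4-dioxohenicosyl)-2,2-dimethyl-4H-1,3-dioxin-4-one F3. Heating F3 in toluene with methanol (110 °C, sealed vessel) expels acetone by a retro-hetero-Diels–Alder reaction. The resulting acylketene tetracos-1-ene-1,3,5,7-tetrone F4 is trapped by methanol, and the fallback comes back to the route at 5.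

**Risk 2, step 3.**
- The chain may close in the Claisen fold.
- The ester may acylate the C5 enol oxygen.
- Methoxide may fragment the chain by retro-Claisen cleavage.

The fallback forms the same C2–C7 aldol bond, but with C1 locked in a heterocycle. The chain then lies trans to that carbonyl across the ring alkene, so neither Claisen closure nor lactonisation is geometrically possible. It sets out from 3 by way of F1 and F3 as described above. F3 is not opened but treated with Et3N in CH2Cl2 at rt. The dioxinone C5 adds to the far ketone, and loss of water should give 5-heptadecyl-7-hydroxy-2,2-dimethyl-4H-1,3-benzodioxin-4-one F5. Its only free hydroxyl is methylated with 8 (K2CO3, acetone) to 5-heptadecyl-7-methoxy-2,2-dimethyl-4H-1,3-benzodioxin-4-one F6. Hot KOH in ethylene glycol cleaves the acetonide ester, and the fallback comes back to the route at 10, which goes on to 11 in the same pot.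

**Risk 3, step 1.**
- Deprotonation of the pyranone to an unreactive vinylogous carboxylate may stall the ring opening.
- The product may close back to the lactone during acid work-up or on warming.

The fallback builds the ester end by C–C bond formation instead of lactone opening. It sets out from 1, which in boiling water opens and decarboxylates to pentane-2,4-dione F7. F7 is doubly deprotonated (NaH, then nBuLi, THF, 0 °C) and methoxycarbonylated at the terminal carbon with dimethyl carbonate. The fallback comes back to the route at 2.

Further compounds
F1 | step 2 | N-methoxy-N-methyloctadecanamide | CCCCCCCCCCCCCCCCCC(=O)N(C)OC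
F2 | step 2 | 2,2-dimethyl-6-(2-oxopropyl)-4H-1,3-dioxin-4-one | CC(=O)CC1=CC(=O)OC(C)(C)O1
F3 | step 2 | 6-(2,4-dioxohenicosyl)-2,2-dimethyl-4H-1,3-dioxin-4-one | CCCCCCCCCCCCCCCCCC(=O)CC(=O)CC1=CC(=O)OC(C)(C)O1
F4 | step 2 | tetracos-1-ene-1,3,5,7-tetrone (acylketene, transient) | CCCCCCCCCCCCCCCCCC(=O)CC(=O)CC(=O)C=C=O
F5 | step 3 | 5-heptadecyl-7-hydroxy-2,2-dimethyl-4H-1,3-benzodioxin-4-one | CCCCCCCCCCCCCCCCCC1=CC(O)=CC2=C1C(=O)OC(C)(C)O2
F6 | step 3 | 5-heptadecyl-7-methoxy-2,2-dimethyl-4H-1,3-benzodioxin-4-one | CCCCCCCCCCCCCCCCCC1=CC(OC)=CC2=C1C(=O)OC(C)(C)O2
F7 | step 1 | pentane-2,4-dione | CC(=O)CC(C)=O
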